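In the autumn run target and starting material together make 100% of the charge at the last reading, so the fraction of starting material left gives the target too.

| setting | autumn | dusk | spring | flask |
|---|---|---|---|---|
| starting material | 0.57 M | 0.57 M | 0.57 M | 0.57 M |
| reagent | 0.456 M | 0.456 M | 0.456 M | 0.456 M |
| second substrate | 0.057 M | 0.086 M | 0.114 M | 0.114 M |
| catalyst | 0.57 mM | 0.57 mM | 0.28 mM | 0.57 mM |
| remark | run made earlier | run made earlier | run made earlier |  |
| time |  |  |  | 25 h |

| run | time / h | target / % | starting material / % |
|---|---|---|---|
| autumn | 2.00 | 27.2 | 72.9 |
| autumn | 6.00 | 27.6 | 72.0 |
| autumn | 10.0 | 27.9 | 72.4 |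
| autumn | 15.0 | 28.1 | 72.3 |
| autumn | 25.0 | 28.2 | 72.7 |
| autumn | 30.0 | 28.1 | 72.1 |
| dusk | 5.00 | 25.9 | 73.6 |
| dusk | 10.0 | 26.1 | 73.3 |
| dusk | 15.0 | 25.7 | 73.8 |
| dusk | 20.0 | 26.2 | 74.0 |
| dusk | 25.0 | 26.4 | 74.1 |
| dusk | 30.0 | 25.9 | 73.7 |
| spring | 6.00 | 25.2 | 75.5 |
| spring | 12.0 | 24.1 | 75.6 |
| spring | 20.0 | 24.7 | 74.9 |
| spring | 25.0 | 24.6 | 75.6 |
| spring | 30.0 | 24.4 | 75.4 |

(readings scatter by 0.3 percentage points)

- the numbers in the tables scatter by 0.3 percentage points (one standard deviation)
- the reaction counts as stopped when no species that holds the starting material changes by six tenths of a point or more over the second half of the time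

1. at 25 h, what has stopped the reaction, if anything has (forward and back rates have come level / no working catalyst is left / it is still moving / all of the starting material has reacted / the reagent has run out first)
2. target at 25 h, in percent of the starting material charged

**Have the earlier runs stopped?** They look flat. Over their last 3 readings the target averages 28.1% in autumn, 26.2% in dusk and 24.6% in spring.

**Stopped by what?** Try a balance between starting material, reagent and target. I define the carried quantity as the mass-action quotient, the apparent equilibrium constant, [target]/([starting material][reagent]), where [reagent] is its charge less the second substrate charged, less [target].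

**The second substrate is not in the readings. Why subtract it?** That is a trial assumption: each molecule of second substrate removes one of reagent. The test is that the second substrate charge doubles from autumn to spring, and the quotient reads 1.64 /M, 1.60 /M and 1.61 /M. I carry their mean, 1.62 /M.

**Could dying catalyst cause the stop?** Spring has half the catalyst of dusk, yet its quotient stays close, which points to level rates.

**And this flask?** The flask's net reagent is 0.342 M, and solving the quotient for the fraction left gives, by my reckoning, target 24.6%. The flask has twice spring's catalyst, and it runs 25 h, longer than the 6.00 h at which spring already read 25.2%.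

The forecast says forward and back rates have come level, with 24.6% between 24% and 25.2%, on the view “It behaves like a co-product pushing back on an equilibrium”.

The flask gives forward and back rates have come level, with 24.5%.

    starting material + reagent + catalyst ⇌ catalyst + target (K = 1.60 /M, k = 0.609 /M²/s)
    second substrate + reagent + catalyst → catalyst + second product (k = 2.43 /M²/s)

In the flask the reversible step, taken by itself and both ways together, relaxes at 25.0 h with a half-life of 0.441 h, shorter than the 25 h of the run. At that time 76% of the starting material and 44% of the reagent remain, 100% of the catalyst can still turn over, and the end state gives a quotient of 1.60 /M. For a neighbour flask charged with 1.8 M of reagent, the carried 1.62 /M gives 67.8%, and that neighbour holds 67.5% of target.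

The readings stem from a simulated flask for an exercise, and the scatter is random.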